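A direct plan would acylate and C-prenylate phloroglucinol to the monomers A1 (2-methylbutanoyl) and A2 (isobutyryl), convert A2 with 6-methylheptanal and a sulfinate into the benzylic sulfone A3, and add A1 to the o-quinone methide A4 released from A3 under a chiral catalyst. Its weakest steps would be:
- the sulfone-forming condensation, because the benzylic cation could be taken up by a second A2 and A3 would be labile;
- the catalyst-controlled addition to A4, because one face of a planar electrophile with two similar flanks would have to be chosen and the product could re-ionise and scramble;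
- the aqueous mono-C-prenylation, because O- and di-alkylation would compete, twice.

The methine carbon that carries the two almost identical rings is read as C3 of a 3-alkylglutaric acid. Catalytic methanolysis of the prochiral anhydride sets this centre while its two arms (CO2H and CO2Me) are still very different. Each arm is then grown into a complete benzene ring: the acid becomes a ketene that takes up a prenyl siloxyalkyne ([2+2]) and then siloxyacetylene (benzannulation). One annulation fixes all six ring positions: arm, three oxygens, prenyl and a single free CH beside the only unsilylated oxygen, where the acyl group later arrives by O-to-C migration. No quinone methide is formed, no catalyst has to tell the rings apart, and no phenolate is prenylated.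

Key step: step 8

Assumption: which pseudo-enantiomeric cinchona catalyst delivers the (R)-hemiester in step 4 is fixed by a test run; if the more selective catalyst gave the (S)-acid, the order in which the two acyl groups are introduced would simply be exchanged.

Ring B is the isobutyryl ring (built first), ring A the 2-methylbutanoyl ring.

**Step 1**
Reactants: 1 6-methylheptanal; 2 diethyl malonate
Product: 4 tetraethyl 2-(5-methylhexyl)propane-1,1,3,3-tetracarboxylate, via alkylidene malonate 3 (not isolated)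
Conditions: 2 (2.2 equiv), piperidine (0.1 equiv), AcOH (0.1 equiv), toluene, reflux, Dean–Stark; then NaOEt (0.2 equiv), EtOH, rt
Reagents that add atoms: none
Why: Knoevenagel condensation followed by Michael addition of a second malonate to alkylidene malonate 3 gives the 2:1 adduct, the standard entry to 3-alkylglutaric acids.

**Step 2**
Reactants: 4 tetraethyl 2-(5-methylhexyl)propane-1,1,3,3-tetracarboxylate
Product: 5 3-(5-methylhexyl)pentanedioic acid
Conditions: 6 M HCl, reflux; crystallisation
Reagents that add atoms: water, O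
Why: Acid hydrolysis of the four esters and decarboxylation of both malonic acid units should leave the symmetrical 3-substituted glutaric acid, which has no stereocentre yet.

**Step 3**
Reactants: 5 3-(5-methylhexyl)pentanedioic acid
Product: 6 4-(5-methylhexyl)oxane-2,6-dione (3-(5-methylhexyl)glutaric anhydride)
Conditions: Ac2O, reflux; volatiles distilled off
Reagents that add atoms: none
Why: Cyclodehydration of a 1,5-diacid with acetic anhydride gives the six-membered prochiral anhydride.

**Step 4**
Reactants: 6 4-(5-methylhexyl)oxane-2,6-dione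
Product: 7 (3R)-5-methoxy-3-(5-methylhexyl)-5-oxopentanoic acid
Conditions: MeOH (10 equiv), 1-[3,5-bis(trifluoromethyl)phenyl]-3-[(8α,9S)-6′-methoxycinchonan-9-yl]thiourea or its quinidine-derived pseudo-enantiomer (10 mol%), MTBE, −20 °C; acid–base extraction; enantiomeric purity checked by chiral HPLC and raised, if needed, by crystallisation of a 1-phenylethylammonium salt
Reagents that add atoms: methanol, CO
Why: Organocatalytic desymmetrisation of a prochiral cyclic anhydride (the reaction type used for 3-alkylglutaric anhydrides): the quinuclidine activates methanol as a general base while the thiourea binds one of the two enantiotopic carbonyl groups, so the catalyst alone sets the stereocentre at a stage where its two arms differ strongly.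

**Step 5**
Reactants: 8 ethyl 4-methylpent-3-enoate
Product: 11 [(5-methylhex-4-en-1-yn-1-yl)oxy]tri(propan-2-yl)silane, via dibromo enolate 9 (not isolated), via lithium ynolate 10 (not isolated)
Conditions: CH2Br2 (2.2 equiv), LiTMP (2.2 equiv), THF, −78 °C; 8; n-BuLi (2.5 equiv), −78 → 0 °C; i-Pr3SiCl (1.2 equiv), −78 °C → rt; pentane work-up, distillation
Reagents that add atoms: dibromomethane, BrCBr; chlorotri(propan-2-yl)silane, CC(C)[Si](Cl)(C(C)C)C(C)C
Why: Kowalski ester homologation stopped at the ynolate: dibromomethyllithium adds to the ester, the dibromo enolate 9 undergoes bromine–lithium exchange and carbenoid 1,2-shift to ynolate 10, and the bulky silyl chloride traps it on oxygen.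

**Step 6**
Reactants: 12 acetylene
Product: 15 (ethynyloxy)tri(propan-2-yl)silane, via lithium acetylide 13 (not isolated), via lithium ethynolate 14 (not isolated)
Conditions: n-BuLi (1.0 equiv), THF, −78 °C; LiOOt-Bu (1.0 equiv, from t-BuOOH and LiN(SiMe3)2), −78 → −20 °C; i-Pr3SiOTf (1.0 equiv), −78 °C; pentane extraction, distillation
Reagents that add atoms: tert-butyl hydroperoxide, CC(C)(C)OO; tri(propan-2-yl)silyl trifluoromethanesulfonate, CC(C)[Si](OS(=O)(=O)C(F)(F)F)(C(C)C)C(C)C
Why: Julia-type oxygenation of a lithium acetylide by the electrophilic oxygen of lithium tert-butyl peroxide gives the parent ynolate, and the hard, bulky silyl triflate is chosen to favour O- over C-silylation.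

**Step 7**
Reactants: 7 (3R)-5-methoxy-3-(5-methylhexyl)-5-oxopentanoic acid; 11 [(5-methylhex-4-en-1-yn-1-yl)oxy]tri(propan-2-yl)silane
Product: 18 methyl (3S)-8-methyl-3-[3-(3-methylbut-2-en-1-yl)-4-oxo-2-(triisopropylsilyloxy)cyclobut-2-en-1-yl]nonanoate (both epimers at the ring sp3 carbon), via acid chloride 16 (not isolated), via ketene 17 (not isolated)
Conditions: 1-chloro-N,N,2-trimethylprop-1-en-1-amine (1.05 equiv), CH2Cl2, 0 °C → rt; then added over 2 h to 11 (1.3 equiv), Et3N (1.5 equiv), CH2Cl2, rt; filtration, evaporation, used crude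
Reagents that add atoms: none
Why: The acid chloride, made under neutral conditions, is dehydrochlorinated to aldoketene 17, which undergoes the regioselective [2+2] cycloaddition of ketenes with siloxyalkynes (nucleophilic alkyne β-carbon to the ketene carbonyl carbon); the new ring sp3 centre is uncontrolled and vanishes in step 8, and the glutarate centre, β to the carbonyl group, is not touched.

**Step 8**
Reactants: 18 methyl (3S)-8-methyl-3-[3-(3-methylbut-2-en-1-yl)-4-oxo-2-(triisopropylsilyloxy)cyclobut-2-en-1-yl]nonanoate; 15 (ethynyloxy)tri(propan-2-yl)silane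
Product: 23 (4S)-4-(5-methylhexyl)-6-(3-methylbut-2-en-1-yl)-5,7-bis(triisopropylsilyloxy)-3,4-dihydro-2H-chromen-2-one, via vinylketene 19 (not isolated), via vinylcyclobutenone 20 (not isolated), via dienylketene 21 (not isolated), via hydroxy ester 22 (not isolated)
Conditions: 15 (2.0 equiv), toluene (0.2 M), 80 °C, sealed tube; evaporation of excess 15; then (1S)-(+)-camphor-10-sulfonic acid (5 mol%), toluene, 80 °C, slow argon stream
Reagents that add atoms: none
Why: Danheiser benzannulation in its siloxyalkyne version: thermal 4π-electrocyclic opening of 18 gives siloxy-vinylketene 19, whose ketene C=C adds to 15 in a [2+2] cycloaddition to give 20, and 4π opening of 20 to dienylketene 21 followed by 6π-electrocyclic closure and tautomerisation delivers phenol 22. The closest known reaction is the annulation of 3-alkyl- or 2,3-dialkylcyclobutenones with triisopropylsiloxyalkynes to resorcinol monosilyl ethers, and the use of a 3-siloxycyclobutenone, itself the known type of product of a ketene–siloxyalkyne cycloaddition, extends it to the phloroglucinol pattern. The carbocycle is closed by the 6π-electrocyclisation (two carbons from the glutarate arm, two from 11, two from 15), and the lactone by acid-catalysed 6-exo-trig acyl substitution of the new phenol on the methyl ester, helped by the substituted benzylic tether and driven by loss of methanol. No new stereocentre remains, since the ring sp3 carbon of 18 becomes aromatic and the glutarate centre, never α to a carbonyl group, takes no part in any pericyclic step. The step needs regioselectivity, which the polarisation of the partners secures (CH terminus of 15 to the ketene carbonyl carbon), so that arm, prenyl group, free CH and the three oxygens can only appear in the required order, with the single unsilylated oxygen next to the arm, where it is stored as the lactone. Outward rotation of the alkyl arm in the opening of 18 should keep the methine hydrogen away from the ketene carbon, so that a 1,5-hydrogen shift should not compete.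

**Step 9**
Reactants: 23 (4S)-4-(5-methylhexyl)-6-(3-methylbut-2-en-1-yl)-5,7-bis(triisopropylsilyloxy)-3,4-dihydro-2H-chromen-2-one; 24 2-methylpropanoic anhydride
Product: 26 (3S)-8-methyl-3-[2-(2-methylpropanoyloxy)-5-(3-methylbut-2-en-1-yl)-4,6-bis(triisopropylsilyloxy)phenyl]nonanoic acid, via dipotassium salt 25 (not isolated)
Conditions: KOSiMe3 (2.2 equiv), THF, 0 °C, argon; then 24 (1.3 equiv), 0 °C; H2O (15 min), then cold 0.5 M HCl to pH 4
Reagents that add atoms: potassium trimethylsilanolate, C[Si](C)(C)[O-].[K+]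
Why: Silanolate cleaves the aryl lactone at the acyl carbon to the phenoxide–carboxylate pair 25 (the hindered aryl silyl ethers should be spared at 0 °C), and the far more nucleophilic phenoxide is then acylated by the anhydride, which caps the phenol before the acid is set free so that the lactone cannot re-form.

**Step 10**
Reactants: 26 (3S)-8-methyl-3-[2-(2-methylpropanoyloxy)-5-(3-methylbut-2-en-1-yl)-4,6-bis(triisopropylsilyloxy)phenyl]nonanoic acid; 11 [(5-methylhex-4-en-1-yn-1-yl)oxy]tri(propan-2-yl)silane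
Product: 29 2-[(1S)-6-methyl-1-[3-(3-methylbut-2-en-1-yl)-4-oxo-2-(triisopropylsilyloxy)cyclobut-2-en-1-yl]heptyl]-4-(3-methylbut-2-en-1-yl)-3,5-bis(triisopropylsilyloxy)phenyl 2-methylpropanoate (both epimers at the ring sp3 carbon), via acid chloride 27 (not isolated), via ketene 28 (not isolated)
Conditions: 1-chloro-N,N,2-trimethylprop-1-en-1-amine (1.05 equiv), CH2Cl2, 0 °C → rt; then added over 2 h to 11 (1.3 equiv), Et3N (1.5 equiv), CH2Cl2, rt; filtration, evaporation, used crude
Reagents that add atoms: none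
Why: Same ketene–siloxyalkyne [2+2] cycloaddition as in step 7; the aryl isobutyrate, the silyl ethers and the prenyl groups are inert to the neutral chlorination and to triethylamine, and the methine is again β to the reacting carbonyl group.

**Step 11**
Reactants: 29 cyclobutenone of ring A (see step 10); 15 (ethynyloxy)tri(propan-2-yl)silane
Product: 33 2-[(1S)-1-[2-hydroxy-5-(3-methylbut-2-en-1-yl)-4,6-bis(triisopropylsilyloxy)phenyl]-6-methylheptyl]-4-(3-methylbut-2-en-1-yl)-3,5-bis(triisopropylsilyloxy)phenyl 2-methylpropanoate, via vinylketene 30 (not isolated), via vinylcyclobutenone 31 (not isolated), via dienylketene 32 (not isolated)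
Conditions: 15 (2.0 equiv), toluene (0.2 M), 80 °C, sealed tube; evaporation; used at once without chromatography
Reagents that add atoms: none
Why: Second Danheiser benzannulation with the same cascade and regiochemistry as in step 8; the phenol is acylated at once because a free phenol beside the aryl ester of ring B could pass the isobutyryl group from one oxygen to the other, which would interchange the two rings and erode the methine configuration.

**Step 12**
Reactants: 33 phenol of ring A beside the isobutyrate of ring B (see step 11); 34 (2R)-2-methylbutanoic acid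
Product: 36 2-[(1R)-1-{2-[(2R)-2-methylbutanoyloxy]-5-(3-methylbut-2-en-1-yl)-4,6-bis(triisopropylsilyloxy)phenyl}-6-methylheptyl]-4-(3-methylbut-2-en-1-yl)-3,5-bis(triisopropylsilyloxy)phenyl 2-methylpropanoate, via acid chloride 35 (not isolated)
Conditions: 34 (1.5 equiv), 1-chloro-N,N,2-trimethylprop-1-en-1-amine (1.5 equiv), CH2Cl2, 0 °C; then 33, pyridine (3 equiv), CH2Cl2, −20 → 0 °C; diastereomer content checked by HPLC
Reagents that add atoms: none
Why: Acylation of the phenol through the acylpyridinium ion under weakly basic conditions: pyridine should neither form a ketene from the α-branched acid chloride (the (R) centre is kept) nor ionise the phenol, which keeps the O-to-O acyl transfer between the rings slow.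

**Step 13**
Reactants: 36 mixed diester (see step 12)
Product: 37 1-{2-hydroxy-3-[(1R)-1-{2-hydroxy-3-[(2R)-2-methylbutanoyl]-5-(3-methylbut-2-en-1-yl)-4,6-bis(triisopropylsilyloxy)phenyl}-6-methylheptyl]-5-(3-methylbut-2-en-1-yl)-4,6-bis(triisopropylsilyloxy)phenyl}-2-methylpropan-1-one
Conditions: hν (254 nm, low-pressure Hg lamp, quartz), degassed cyclohexane (5 mM), 20 °C
Reagents that add atoms: none
Why: Twofold photo-Fries rearrangement: excitation of each aryl ester leads to homolysis of the ArO–acyl bond and recombination of the caged acyl–phenoxyl pair at the only unsubstituted ortho carbon (the other ortho and the para position are substituted), then tautomerisation to the chelated o-hydroxyaryl ketone; the α-centre of the 2-methylbutanoyl radical should survive because cage recombination is faster than decarbonylation.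

**Step 14**
Reactants: 37 bis-ketone tetrasilyl ether (see step 13)
Product: 38 CNP0279787.1, (2R)-2-methyl-1-{2,4,6-trihydroxy-3-(3-methylbut-2-en-1-yl)-5-[(1R)-6-methyl-1-[2,4,6-trihydroxy-3-(3-methylbut-2-en-1-yl)-5-(2-methylpropanoyl)phenyl]heptyl]phenyl}butan-1-one
Conditions: Bu4NF (4.4 equiv), AcOH (5 equiv), THF, 0 °C; pH 6 phosphate buffer work-up; reverse-phase chromatography
Reagents that add atoms: none
Why: Fluoride cleaves the four aryl silyl ethers, while the acetic acid buffer keeps the medium from becoming basic enough to enolise the 2-methylbutanoyl ketone or to open a retro-Friedel–Crafts path at the methine; prenyl groups and ketones are inert.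

**Compound list**
1 | 6-methylheptanal | CC(C)CCCCC=O | starting material
2 | diethyl malonate | CCOC(=O)CC(=O)OCC | starting material
3 | diethyl 2-(6-methylheptylidene)propanedioate | CCOC(=O)C(=CCCCCC(C)C)C(=O)OCC | intermediate
4 | tetraethyl 2-(5-methylhexyl)propane-1,1,3,3-tetracarboxylate | CCOC(=O)C(C(=O)OCC)C(CCCCC(C)C)C(C(=O)OCC)C(=O)OCC | intermediate
5 | 3-(5-methylhexyl)pentanedioic acid | CC(C)CCCCC(CC(=O)O)CC(=O)O | intermediate
6 | 4-(5-methylhexyl)oxane-2,6-dione | CC(C)CCCCC1CC(=O)OC(=O)C1 | intermediate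
7 | (3R)-5-methoxy-3-(5-methylhexyl)-5-oxopentanoic acid | OC(=O)C[C@@H](CCCCC(C)C)CC(=O)OC | intermediate
8 | ethyl 4-methylpent-3-enoate | CCOC(=O)CC=C(C)C | starting material
9 | lithium 1,1-dibromo-5-methylhexa-1,4-dien-2-olate | [Li+].[O-]C(CC=C(C)C)=C(Br)Br | intermediate
10 | lithium 5-methylhex-4-en-1-yn-1-olate | [Li+].[O-]C#CCC=C(C)C | intermediate
11 | [(5-methylhex-4-en-1-yn-1-yl)oxy]tri(propan-2-yl)silane (prenyl siloxyalkyne) | CC(C)=CCC#CO[Si](C(C)C)(C(C)C)C(C)C | intermediate
12 | acetylene | C#C | starting material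
13 | lithium acetylide | [Li]C#C | intermediate
14 | lithium ethynolate | [Li+].[O-]C#C | intermediate
15 | (ethynyloxy)tri(propan-2-yl)silane (triisopropylsiloxyacetylene) | C#CO[Si](C(C)C)(C(C)C)C(C)C | intermediate
16 | methyl (3S)-5-chloro-3-(5-methylhexyl)-5-oxopentanoate | ClC(=O)C[C@@H](CCCCC(C)C)CC(=O)OC | intermediate
17 | methyl (3S)-8-methyl-3-(2-oxoethenyl)nonanoate (ketene) | O=C=C[C@@H](CCCCC(C)C)CC(=O)OC | intermediate
18 | methyl (3S)-8-methyl-3-[3-(3-methylbut-2-en-1-yl)-4-oxo-2-(triisopropylsilyloxy)cyclobut-2-en-1-yl]nonanoate, both epimers at the ring sp3 carbon | O=C1C(CC=C(C)C)=C(O[Si](C(C)C)(C(C)C)C(C)C)C1[C@@H](CCCCC(C)C)CC(=O)OC | intermediate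
19 | methyl (3S)-8-methyl-3-[3-(3-methylbut-2-en-1-yl)-4-oxo-2-(triisopropylsilyloxy)buta-1,3-dien-1-yl]nonanoate (siloxy-vinylketene, enol ether geometry of no consequence) | O=C=C(CC=C(C)C)C(O[Si](C(C)C)(C(C)C)C(C)C)=C[C@@H](CCCCC(C)C)CC(=O)OC | intermediate
20 | methyl (3S)-8-methyl-3-{2-[1-(3-methylbut-2-en-1-yl)-2-oxo-4-(triisopropylsilyloxy)cyclobut-3-en-1-yl]-2-(triisopropylsilyloxy)ethenyl}nonanoate (4-vinylcyclobutenone) | O=C1C=C(O[Si](C(C)C)(C(C)C)C(C)C)C1(CC=C(C)C)C(O[Si](C(C)C)(C(C)C)C(C)C)=C[C@@H](CCCCC(C)C)CC(=O)OC | intermediate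
21 | methyl (3S)-8-methyl-3-[3-(3-methylbut-2-en-1-yl)-6-oxo-2,4-bis(triisopropylsilyloxy)hexa-1,3,5-trien-1-yl]nonanoate (dienylketene) | O=C=CC(O[Si](C(C)C)(C(C)C)C(C)C)=C(CC=C(C)C)C(O[Si](C(C)C)(C(C)C)C(C)C)=C[C@@H](CCCCC(C)C)CC(=O)OC | intermediate
22 | methyl (3S)-3-[2-hydroxy-5-(3-methylbut-2-en-1-yl)-4,6-bis(triisopropylsilyloxy)phenyl]-8-methylnonanoate | Oc1cc(O[Si](C(C)C)(C(C)C)C(C)C)c(CC=C(C)C)c(O[Si](C(C)C)(C(C)C)C(C)C)c1[C@@H](CCCCC(C)C)CC(=O)OC | intermediate
23 | (4S)-4-(5-methylhexyl)-6-(3-methylbut-2-en-1-yl)-5,7-bis(triisopropylsilyloxy)-3,4-dihydro-2H-chromen-2-one | O=C1C[C@H](CCCCC(C)C)c2c(O1)cc(O[Si](C(C)C)(C(C)C)C(C)C)c(CC=C(C)C)c2O[Si](C(C)C)(C(C)C)C(C)C | intermediate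
24 | 2-methylpropanoic anhydride | CC(C)C(=O)OC(=O)C(C)C | starting material
25 | dipotassium (3S)-8-methyl-3-[5-(3-methylbut-2-en-1-yl)-2-oxido-4,6-bis(triisopropylsilyloxy)phenyl]nonanoate | [K+].[K+].[O-]C(=O)C[C@H](CCCCC(C)C)c1c([O-])cc(O[Si](C(C)C)(C(C)C)C(C)C)c(CC=C(C)C)c1O[Si](C(C)C)(C(C)C)C(C)C | intermediate
26 | (3S)-8-methyl-3-[2-(2-methylpropanoyloxy)-5-(3-methylbut-2-en-1-yl)-4,6-bis(triisopropylsilyloxy)phenyl]nonanoic acid | CC(C)C(=O)Oc1cc(O[Si](C(C)C)(C(C)C)C(C)C)c(CC=C(C)C)c(O[Si](C(C)C)(C(C)C)C(C)C)c1[C@@H](CCCCC(C)C)CC(=O)O | intermediate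
27 | (3S)-8-methyl-3-[2-(2-methylpropanoyloxy)-5-(3-methylbut-2-en-1-yl)-4,6-bis(triisopropylsilyloxy)phenyl]nonanoyl chloride | CC(C)C(=O)Oc1cc(O[Si](C(C)C)(C(C)C)C(C)C)c(CC=C(C)C)c(O[Si](C(C)C)(C(C)C)C(C)C)c1[C@@H](CCCCC(C)C)CC(=O)Cl | intermediate
28 | 2-[(3S)-8-methyl-1-oxonon-1-en-3-yl]-4-(3-methylbut-2-en-1-yl)-3,5-bis(triisopropylsilyloxy)phenyl 2-methylpropanoate (ketene) | CC(C)C(=O)Oc1cc(O[Si](C(C)C)(C(C)C)C(C)C)c(CC=C(C)C)c(O[Si](C(C)C)(C(C)C)C(C)C)c1[C@@H](CCCCC(C)C)C=C=O | intermediate
29 | 2-[(1S)-6-methyl-1-[3-(3-methylbut-2-en-1-yl)-4-oxo-2-(triisopropylsilyloxy)cyclobut-2-en-1-yl]heptyl]-4-(3-methylbut-2-en-1-yl)-3,5-bis(triisopropylsilyloxy)phenyl 2-methylpropanoate, both epimers at the ring sp3 carbon | CC(C)C(=O)Oc1cc(O[Si](C(C)C)(C(C)C)C(C)C)c(CC=C(C)C)c(O[Si](C(C)C)(C(C)C)C(C)C)c1[C@@H](CCCCC(C)C)C1C(=O)C(CC=C(C)C)=C1O[Si](C(C)C)(C(C)C)C(C)C | intermediate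
30 | siloxy-vinylketene from 29 (ring-B aryl–CH(5-methylhexyl)–CH=C(OSi)–C(prenyl)=C=O) | CC(C)C(=O)Oc1cc(O[Si](C(C)C)(C(C)C)C(C)C)c(CC=C(C)C)c(O[Si](C(C)C)(C(C)C)C(C)C)c1[C@@H](CCCCC(C)C)C=C(O[Si](C(C)C)(C(C)C)C(C)C)C(CC=C(C)C)=C=O | intermediate
31 | 4-vinylcyclobutenone from 30 and 15 (4-prenyl-3-siloxy-4-(1-siloxyalkenyl)cyclobut-2-enone) | CC(C)C(=O)Oc1cc(O[Si](C(C)C)(C(C)C)C(C)C)c(CC=C(C)C)c(O[Si](C(C)C)(C(C)C)C(C)C)c1[C@@H](CCCCC(C)C)C=C(O[Si](C(C)C)(C(C)C)C(C)C)C1(CC=C(C)C)C(=O)C=C1O[Si](C(C)C)(C(C)C)C(C)C | intermediate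
32 | dienylketene from 31 | CC(C)C(=O)Oc1cc(O[Si](C(C)C)(C(C)C)C(C)C)c(CC=C(C)C)c(O[Si](C(C)C)(C(C)C)C(C)C)c1[C@@H](CCCCC(C)C)C=C(O[Si](C(C)C)(C(C)C)C(C)C)C(CC=C(C)C)=C(O[Si](C(C)C)(C(C)C)C(C)C)C=C=O | intermediate
33 | 2-[(1S)-1-[2-hydroxy-5-(3-methylbut-2-en-1-yl)-4,6-bis(triisopropylsilyloxy)phenyl]-6-methylheptyl]-4-(3-methylbut-2-en-1-yl)-3,5-bis(triisopropylsilyloxy)phenyl 2-methylpropanoate | CC(C)C(=O)Oc1cc(O[Si](C(C)C)(C(C)C)C(C)C)c(CC=C(C)C)c(O[Si](C(C)C)(C(C)C)C(C)C)c1[C@@H](CCCCC(C)C)c1c(O)cc(O[Si](C(C)C)(C(C)C)C(C)C)c(CC=C(C)C)c1O[Si](C(C)C)(C(C)C)C(C)C | intermediate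
34 | (2R)-2-methylbutanoic acid | CC[C@@H](C)C(=O)O | starting material
35 | (2R)-2-methylbutanoyl chloride | CC[C@@H](C)C(=O)Cl | intermediate
36 | 2-[(1R)-1-{2-[(2R)-2-methylbutanoyloxy]-5-(3-methylbut-2-en-1-yl)-4,6-bis(triisopropylsilyloxy)phenyl}-6-methylheptyl]-4-(3-methylbut-2-en-1-yl)-3,5-bis(triisopropylsilyloxy)phenyl 2-methylpropanoate | CC(C)C(=O)Oc1cc(O[Si](C(C)C)(C(C)C)C(C)C)c(CC=C(C)C)c(O[Si](C(C)C)(C(C)C)C(C)C)c1[C@@H](CCCCC(C)C)c1c(OC(=O)[C@H](C)CC)cc(O[Si](C(C)C)(C(C)C)C(C)C)c(CC=C(C)C)c1O[Si](C(C)C)(C(C)C)C(C)C | intermediate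
37 | 1-{2-hydroxy-3-[(1R)-1-{2-hydroxy-3-[(2R)-2-methylbutanoyl]-5-(3-methylbut-2-en-1-yl)-4,6-bis(triisopropylsilyloxy)phenyl}-6-methylheptyl]-5-(3-methylbut-2-en-1-yl)-4,6-bis(triisopropylsilyloxy)phenyl}-2-methylpropan-1-one | Oc1c(C(=O)C(C)C)c(O[Si](C(C)C)(C(C)C)C(C)C)c(CC=C(C)C)c(O[Si](C(C)C)(C(C)C)C(C)C)c1[C@@H](CCCCC(C)C)c1c(O)c(C(=O)[C@H](C)CC)c(O[Si](C(C)C)(C(C)C)C(C)C)c(CC=C(C)C)c1O[Si](C(C)C)(C(C)C)C(C)C | intermediate
38 | CNP0279787.1, (2R)-2-methyl-1-{2,4,6-trihydroxy-3-(3-methylbut-2-en-1-yl)-5-[(1R)-6-methyl-1-[2,4,6-trihydroxy-3-(3-methylbut-2-en-1-yl)-5-(2-methylpropanoyl)phenyl]heptyl]phenyl}butan-1-one | Oc1c(C(=O)C(C)C)c(O)c(CC=C(C)C)c(O)c1[C@@H](CCCCC(C)C)c1c(O)c(C(=O)[C@H](C)CC)c(O)c(CC=C(C)C)c1O | target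

**Step count**
Total: 14 steps. Longest linear sequence: 12 steps (steps 1–4 and 7–14).

**Steps most likely to fail**

Step 8 (the same reaction recurs in step 11). The siloxy group makes cyclobutenone 18 a vinylogous silyl ester, so it may be hydrolysed, or the electron-rich vinylketene 19 may be lost to dimerisation before it meets 15. The fallback builds ring B by ionic chemistry; it sets out from anhydride 6 and comes back at lactone 23. Anhydride 6 would be opened with methanol under the pseudo-enantiomeric catalyst to (3S)-5-methoxy-3-(5-methylhexyl)-5-oxopentanoic acid F1. Its lithium carboxylate would be acylated at the ester group by the dianion (NaH, then n-BuLi, THF) of methyl 2-(3-methylbut-2-en-1-yl)-3-oxobutanoate F2 (Huckin–Weiler γ-acylation), giving (3R)-9-methoxy-3-(5-methylhexyl)-8-(3-methylbut-2-en-1-yl)-5,7,9-trioxononanoic acid F3. Here the carboxylate protects the second arm from Dieckmann closure. Mg(OMe)2 in methanol would close the ring by Claisen condensation, the ionic route from 3,5-dioxo esters to phloroglucinols. Acidic work-up would then lactonise the acid arm onto the ortho hydroxyl beside the ring CH to give (4S)-5,7-dihydroxy-4-(5-methylhexyl)-6-(3-methylbut-2-en-1-yl)-3,4-dihydro-2H-chromen-2-one F4; a regioisomeric lactone would be equilibrated under acid or separated. Silylation (i-Pr3SiOTf, 2,6-lutidine) would give 23.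

Step 13. Once the first o-hydroxyaryl ketone has formed it absorbs most of the light and can take over the excitation of the second ester, so the second migration may stall; escape of the radical pair would give phenol and decarbonylated material. The fallback sets out from 36 and comes back at 37. Iodination of the one free CH of each ring (N-iodosuccinimide, MeCN, 0 °C) would give the diiodide of the mixed diester F5. Treatment with t-BuLi (4.2 equiv, THF–Et2O–pentane, −100 °C) would effect iodine–lithium exchange, and each aryllithium would take over the neighbouring acyl group (anionic ortho-Fries rearrangement), giving 37 after buffered work-up.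

Step 7 (the same reaction recurs in step 10). Amine-promoted dimerisation of the aldoketene may outrun the cycloaddition. The fallback sets out from 7 and comes back at 18. The acid chloride 16 would be brominated at the α-carbon (N-bromosuccinimide, cat. HBr, 1,2-dichloroethane, 70 °C) to methyl (3S)-4-bromo-5-chloro-3-(5-methylhexyl)-5-oxopentanoate F6. Activated Zn in THF at −20 °C would then generate ketene 17 by reductive dehalogenation, without any amine and in the presence of 11, to give 18.

**Further compounds**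
F1 | step 8 | (3S)-5-methoxy-3-(5-methylhexyl)-5-oxopentanoic acid | OC(=O)C[C@H](CCCCC(C)C)CC(=O)OC
F2 | step 8 | methyl 2-(3-methylbut-2-en-1-yl)-3-oxobutanoate | COC(=O)C(CC=C(C)C)C(C)=O
F3 | step 8 | (3R)-9-methoxy-3-(5-methylhexyl)-8-(3-methylbut-2-en-1-yl)-5,7,9-trioxononanoic acid | OC(=O)C[C@H](CCCCC(C)C)CC(=O)CC(=O)C(CC=C(C)C)C(=O)OC
F4 | step 8 | (4S)-5,7-dihydroxy-4-(5-methylhexyl)-6-(3-methylbut-2-en-1-yl)-3,4-dihydro-2H-chromen-2-one | O=C1C[C@H](CCCCC(C)C)c2c(O1)cc(O)c(CC=C(C)C)c2O
F5 | step 13 | diiodide of 36, iodine on the free ring carbon of each ring next to the ester oxygen | CC(C)C(=O)Oc1c(I)c(O[Si](C(C)C)(C(C)C)C(C)C)c(CC=C(C)C)c(O[Si](C(C)C)(C(C)C)C(C)C)c1[C@@H](CCCCC(C)C)c1c(OC(=O)[C@H](C)CC)c(I)c(O[Si](C(C)C)(C(C)C)C(C)C)c(CC=C(C)C)c1O[Si](C(C)C)(C(C)C)C(C)C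
F6 | step 7 | methyl (3S)-4-bromo-5-chloro-3-(5-methylhexyl)-5-oxopentanoate, both epimers at C4 | ClC(=O)C(Br)[C@@H](CCCCC(C)C)CC(=O)OC
A1 | direct plan | (2R)-2-methyl-1-[2,4,6-trihydroxy-3-(3-methylbut-2-en-1-yl)phenyl]butan-1-one | CC[C@@H](C)C(=O)c1c(O)cc(O)c(CC=C(C)C)c1O
A2 | direct plan | 2-methyl-1-[2,4,6-trihydroxy-3-(3-methylbut-2-en-1-yl)phenyl]propan-1-one | CC(C)C(=O)c1c(O)cc(O)c(CC=C(C)C)c1O
A3 | direct plan | 2-methyl-1-{2,4,6-trihydroxy-3-(3-methylbut-2-en-1-yl)-5-[6-methyl-1-(4-methylbenzenesulfonyl)heptyl]phenyl}propan-1-one | CC(C)C(=O)c1c(O)c(CC=C(C)C)c(O)c(C(CCCCC(C)C)S(=O)(=O)c2ccc(C)cc2)c1O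
A4 | direct plan | 3,5-dihydroxy-6-(6-methylheptylidene)-4-(3-methylbut-2-en-1-yl)-2-(2-methylpropanoyl)cyclohexa-2,4-dien-1-one | CC(C)C(=O)C1=C(O)C(CC=C(C)C)=C(O)C(=CCCCCC(C)C)C1=O
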